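Ring A is cut at C11–C1 and C4–C3. In the cyclobutane C4–C5–C11–C10, C4 and C11 flank C5, so they are the α and α′ carbons of a 3,3-disubstituted cyclobutanone, and the C1(=O)–C2=C3(CH3) bridge of ring A is a crotonyl unit. One operation, acylation of the chiral enamine by crotonyl chloride followed by Michael closure, should give the bicyclo[3.1.1]heptane-2,6-dione and set C4, C10 and C11. The precursor is mirror-symmetric 3-(dimethoxymethyl)-3-methylcyclobutanone; its branched acetal at C9, bulkier at C10 than a protected hydroxymethyl group, steers the bridge to the methyl face and already holds the aldehyde oxidation level. Ring B is then grown from C9 and closed onto C5.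

Key step: step 5

Numbering used for all intermediates: C1 ketone, C2=C3 (C3 bears CH3), cyclobutane C4–C5–C11–C10, ring B C5–C6(CH3)2–C7–C8–C9–C10.
Assumption for step 5: the acyl group is taken to add to the enamine carbon anti to the neighbouring ring methyl of the amine; whether this bond or C4–C3 forms first, 6 is defined as the enantiomer that gives 11.
Assumption for step 8: the methyl-ketone enolate made with (−)-Ipc2BCl (from (+)-α-pinene) is taken to add to the Re face of the aldehyde; the antipodal reagent would be used otherwise.
Remark on C3: 11 to 21 are drawn with the C3 methyl on the C5 side; either epimer serves, because step 12 removes this centre.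

Step 1
Reactants: 1 3-methylidenecyclobutane-1-carbonitrile
Product: 2 1-methyl-3-methylidenecyclobutane-1-carbonitrile
Conditions: LiN(iPr)2, THF, −78 °C; then MeI, −78 °C → rt
Reagents that add atoms: iodomethane, CI
Why: Nitrile α-alkylation: the amide base removes the only acidic C–H and the nitrile anion is methylated, which creates the quaternary carbon that becomes C10.

Step 2
Reactants: 2 1-methyl-3-methylidenecyclobutane-1-carbonitrile
Product: 3 1-methyl-3-methylidenecyclobutane-1-carbaldehyde
Conditions: iBu2AlH, CH2Cl2, −78 °C; then 1 M HCl, 0 °C
Reagents that add atoms: water, O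
Why: Half-reduction of a nitrile: one hydride adds, the N-aluminio imine persists until aqueous acid hydrolyses it to the aldehyde, and the quaternary α-carbon rules out enolisation.

Step 3
Reactants: 3 1-methyl-3-methylidenecyclobutane-1-carbaldehyde
Product: 4 1-(dimethoxymethyl)-1-methyl-3-methylidenecyclobutane
Conditions: HC(OMe)3, MeOH, PPTS (cat.), rt
Reagents that add atoms: trimethyl orthoformate, COC(OC)OC
Why: Acid-catalysed acetalisation with the orthoformate as dehydrating agent turns the aldehyde into the base-stable, branched dimethyl acetal that serves as the large C10 substituent in step 5.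

Step 4
Reactants: 4 1-(dimethoxymethyl)-1-methyl-3-methylidenecyclobutane
Product: 5 3-(dimethoxymethyl)-3-methylcyclobutan-1-one
Conditions: O3, CH2Cl2, −78 °C (Sudan Red 7B end point); then Me2S, −78 °C → rt
Reagents that add atoms: ozone, [O-][O+]=O
Why: Ozonolysis with reductive work-up cleaves the only C=C bond to the cyclobutanone, and the indicator dye marks the end point before ozone can oxidise the acetal C–H bond.

Step 5
Reactants: 5 3-(dimethoxymethyl)-3-methylcyclobutan-1-one; 6 trans-2,5-dimethylpyrrolidine (enantiomer chosen for the configuration of 11); 7 (E)-but-2-enoyl chloride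
Product: 11 7-(dimethoxymethyl)-4,7-dimethylbicyclo[3.1.1]heptane-2,6-dione (C10 methyl on the ring A face), via enamine 8 (not isolated), via acylenaminone 9 (not isolated), via iminium chloride 10 (not isolated)
Conditions: 6 (1.1 equiv), 4 Å MS, cyclohexane, 50 °C; then 7, MeCN, −20 → 60 °C; then aq. AcOH–NaOAc (pH 5), rt
Reagents that add atoms: water, O
Why: Proposed new method: enamine 8 is acylated on carbon by 7 (bond C11–C1), the iminium settles as enaminone 9, and its minor tautomer with the enamine toward C4 adds to the enone β-carbon C3 (bond C4–C3) to give iminium 10, which buffered water hydrolyses; the closest known reaction type is the α,α′-annulation of cyclohexanone and cyclopentanone enamines with α,β-unsaturated acid chlorides to bicyclo[3.3.1]nonane- and bicyclo[3.2.1]octane-diones, not yet shown for a cyclobutanone. Ring A closes by a 6-endo-trig Michael addition across the cis-1,3 positions of the four-membered ring, and the exchange of a C=C π bond for a C–C σ bond should outweigh the added strain. C11 and C4 are fixed cis by the three-atom tether, C10 becomes stereogenic with its methyl over ring A because the bridge can only form on the face opposite the branched acetal, and C3 (methyl expected on the C5 side) needs no control since step 12 removes it. The absolute configuration follows from which enantiotopic α-carbon is acylated: the amine methyl next to the enamine carbon shields one face, and only in one of the two enamine regioisomers is the open face also the one anti to the acetal. The second bond has to form syn to the other amine methyl, which is why the small 2,5-dimethylpyrrolidine is used. The step needs C-acylation to win over N-acylation, ring closure to beat opening of the strained 1,3-dione, and a large size difference at C10, which the dimethoxymethyl group supplies.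

Step 6
Reactants: 11 7-(dimethoxymethyl)-4,7-dimethylbicyclo[3.1.1]heptane-2,6-dione
Product: 12 C5 tosylhydrazone of 11
Conditions: TsNHNH2 (1.0 equiv), MeOH, 0 °C → rt
Reagents that add atoms: 4-methylbenzenesulfonohydrazide, Cc1ccc(cc1)S(=O)(=O)NN
Why: Tosylhydrazone formation: the strained, sterically open cyclobutanone carbonyl C5 condenses ahead of the C1 ketone, and the C=N group both removes the electrophile whose adducts could open the four-membered ring by retro-Claisen cleavage and provides the radical acceptor for step 10.

Step 7
Reactants: 12 C5 tosylhydrazone of 11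
Product: 13 C9 aldehyde (7-formyl analogue of 12)
Conditions: LiBF4, MeCN–H2O (50:1), rt → 40 °C
Reagents that add atoms: water, O
Why: Lewis-acid-assisted acetal hydrolysis at near-neutral pH releases the C9 aldehyde, which has no α-hydrogen, while the sulfonylhydrazone, much slower to hydrolyse, stays in place.

Step 8
Reactants: 13 C9 aldehyde; 14 3-methylbut-3-en-2-one
Product: 15 (9R)-β-hydroxy enone (C9–OH; C7 ketone; C6 isopropenyl)
Conditions: 14, (−)-Ipc2BCl, Et3N, Et2O, −78 → 0 °C; then 13, −78 → −20 °C; MeOH, pH 7 buffer
Reagents that add atoms: none
Why: Boron-mediated asymmetric aldol reaction of a methyl ketone: the enol diisopinocampheylborinate formed on the methyl side of 14 adds only to the aldehyde, and the Ipc ligands are expected to direct it to the Re face (reagent control, since the quaternary C10 offers little bias), which gives the 9R carbinol.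

Step 9
Reactants: 15 (9R)-β-hydroxy enone; 16 3-methylbutanal
Product: 17 (7R,9R)-anti-diol 9-O-isovalerate (C7–OH allylic; C6 isopropenyl)
Conditions: 16 (6 equiv), SmI2 (0.3 equiv), THF, −10 °C
Reagents that add atoms: none
Why: Evans–Tishchenko reduction: the samarium-bound hemiacetal formed from the C9 hydroxyl and 16 transfers its hydride intramolecularly through a chair-like six-membered array to the C7 carbonyl, so that C9–O becomes the isovalerate and the new C7 carbinol is 1,3-anti to it (7R), without conjugate reduction of the enone.

Step 10
Reactants: 17 (7R,9R)-anti-diol 9-O-isovalerate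
Product: 19 tricyclic keto alcohol (C5–H; C7–OH; C9 isovalerate; saturated C1 ketone), via hydrazide 18 (not isolated)
Conditions: Fe(acac)3 (0.5 equiv), PhSiH3, EtOH–THF, 50 °C; then NaOAc, EtOH, 75 °C
Reagents that add atoms: none
Why: Hydrogen-atom-transfer-initiated radical cyclisation onto a sulfonylhydrazone followed by base-induced sulfinate loss and extrusion of N2 from the alkyldiazene, both known reaction types: the iron hydride adds H to the methylidene carbon, the tertiary C6 radical is tethered through C7–C8–C9 to the face of C5 opposite ring A and can bond only there, and the bridgehead C5 centre then takes its hydrogen with retention, which places C5–H on the ring A side.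

Step 11
Reactants: 19 tricyclic keto alcohol; 20 3-methylbut-2-enoic acid
Product: 21 2,3-dihydro derivative of the target (C7 senecioate; C9 isovalerate)
Conditions: 20, 2,4,6-Cl3C6H2COCl, Et3N, THF, rt; then 19, DMAP, toluene, 40 °C
Reagents that add atoms: none
Why: Yamaguchi esterification: the mixed anhydride of 20 activated by DMAP acylates the hindered C7 alcohol, the only free hydroxyl, with less double-bond migration than the acid chloride would cause.

Step 12
Reactants: 21 2,3-dihydro derivative of the target
Product: 23 CNP0214473.1 (target), via silyl enol ether 22 (not isolated)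
Conditions: TMSOTf, Et3N, CH2Cl2, 0 °C; then Pd(OAc)2, MeCN, rt
Reagents that add atoms: none
Why: Saegusa–Ito oxidation: the C1 ketone can enolise only toward C2 because C11 is a bridgehead, so a single silyl enol ether forms, and palladation at C2 followed by syn β-hydride elimination from C3 gives the C2=C3 enone and removes the temporary C3 stereocentre.

Compound list
1 | 3-methylidenecyclobutane-1-carbonitrile | C=C1CC(C#N)C1 | starting material
2 | 1-methyl-3-methylidenecyclobutane-1-carbonitrile | C=C1CC(C)(C#N)C1 | intermediate
3 | 1-methyl-3-methylidenecyclobutane-1-carbaldehyde | C=C1CC(C)(C=O)C1 | intermediate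
4 | 1-(dimethoxymethyl)-1-methyl-3-methylidenecyclobutane | C=C1CC(C)(C(OC)OC)C1 | intermediate
5 | 3-(dimethoxymethyl)-3-methylcyclobutan-1-one (achiral, mirror plane through C5 and C10) | COC(OC)C1(C)CC(=O)C1 | intermediate
6 | trans-2,5-dimethylpyrrolidine (one enantiomer; hand of the amine not drawn here or in 8 to 10) | CC1CCC(C)N1 | starting material
7 | (E)-but-2-enoyl chloride | C/C=C/C(Cl)=O | starting material
8 | 1-[3-(dimethoxymethyl)-3-methylcyclobut-1-en-1-yl]-trans-2,5-dimethylpyrrolidine (reacting regioisomer, C=C toward the future C11) | COC(OC)[C@]1(C)CC(=C1)N2C(C)CCC2C | intermediate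
9 | (E)-1-[4-(dimethoxymethyl)-4-methyl-2-(trans-2,5-dimethylpyrrolidin-1-yl)cyclobut-1-en-1-yl]but-2-en-1-one | COC(OC)[C@]1(C)CC(N2C(C)CCC2C)=C1C(=O)/C=C/C | intermediate
10 | 1-[7-(dimethoxymethyl)-4,7-dimethyl-2-oxobicyclo[3.1.1]heptan-6-ylidene]-trans-2,5-dimethylpyrrolidin-1-ium chloride | COC(OC)[C@@]1(C)[C@@H]2C(=O)C[C@@H](C)[C@H]1C2=[N+]3C(C)CCC3C.[Cl-] | intermediate
11 | 7-(dimethoxymethyl)-4,7-dimethylbicyclo[3.1.1]heptane-2,6-dione (C1 and C5 ketones; C10 methyl syn to the C1–C2–C3 bridge, acetal anti; C3 methyl on the C5 side) | COC(OC)[C@@]1(C)[C@@H]2C(=O)C[C@@H](C)[C@H]1C2=O | intermediate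
12 | N'-[7-(dimethoxymethyl)-4,7-dimethyl-2-oxobicyclo[3.1.1]heptan-6-ylidene]-4-methylbenzenesulfonohydrazide | COC(OC)[C@@]1(C)[C@@H]2C(=O)C[C@@H](C)[C@H]1C2=NNS(=O)(=O)c3ccc(C)cc3 | intermediate
13 | N'-(7-formyl-4,7-dimethyl-2-oxobicyclo[3.1.1]heptan-6-ylidene)-4-methylbenzenesulfonohydrazide | O=C[C@@]1(C)[C@@H]2C(=O)C[C@@H](C)[C@H]1C2=NNS(=O)(=O)c3ccc(C)cc3 | intermediate
14 | 3-methylbut-3-en-2-one | CC(=O)C(C)=C | starting material
15 | aldol adduct, 7-[(1R)-1-hydroxy-4-methyl-3-oxopent-4-en-1-yl] analogue of 13 (9R) | C=C(C)C(=O)C[C@@H](O)[C@@]1(C)[C@@H]2C(=O)C[C@@H](C)[C@H]1C2=NNS(=O)(=O)c3ccc(C)cc3 | intermediate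
16 | 3-methylbutanal | CC(C)CC=O | starting material
17 | (1R,3R)-3-hydroxy-4-methyl-1-[bicyclic tosylhydrazone]pent-4-en-1-yl 3-methylbutanoate (7R,9R; 1,3-anti) | C=C(C)[C@H](O)C[C@@H](OC(=O)CC(C)C)[C@@]1(C)[C@@H]2C(=O)C[C@@H](C)[C@H]1C2=NNS(=O)(=O)c3ccc(C)cc3 | intermediate
18 | tricyclic N'-tosylhydrazide (ring B closed by C5–C6; NHNHTs on C5 on the ring A face) | O[C@@H]1C[C@@H](OC(=O)CC(C)C)[C@@]2(C)[C@@H]3C(=O)C[C@@H](C)[C@H]2[C@]3(NNS(=O)(=O)c4ccc(C)cc4)C1(C)C | intermediate
19 | tricyclic keto alcohol (C5–H on the ring A face; 7R hydroxyl; 9R isovalerate; C1 ketone; C2–C3 saturated) | O[C@@H]1C[C@@H](OC(=O)CC(C)C)[C@@]2(C)[C@@H]3C(=O)C[C@@H](C)[C@H]2[C@@H]3C1(C)C | intermediate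
20 | 3-methylbut-2-enoic acid | CC(C)=CC(=O)O | starting material
21 | 2,3-dihydro derivative of the target | CC(C)=CC(=O)O[C@@H]1C[C@@H](OC(=O)CC(C)C)[C@@]2(C)[C@@H]3C(=O)C[C@@H](C)[C@H]2[C@@H]3C1(C)C | intermediate
22 | C1 trimethylsilyl enol ether of 21 (C1=C2) | CC(C)=CC(=O)O[C@@H]1C[C@@H](OC(=O)CC(C)C)[C@@]2(C)[C@@H]3C(O[Si](C)(C)C)=C[C@@H](C)[C@H]2[C@@H]3C1(C)C | intermediate
23 | CNP0214473.1 | CC(C)=CC(=O)O[C@@H]1C[C@@H](OC(=O)CC(C)C)[C@@]2(C)[C@@H]3C(=O)C=C(C)[C@H]2[C@@H]3C1(C)C | target

Total step count: 12. Longest linear sequence: 12 steps (1 to 23).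

Steps most likely to fail

Step 5 (proposed new method). What may go wrong: acylation on nitrogen without carbon–carbon bond formation; arrest at the vinylogous amide 9, because the closing bond must form next to an amine methyl; cleavage of the strained, non-enolisable 1,3-dione during hydrolysis; or weak face discrimination at C10. The fallback makes each bond by a known reaction type and lets a chiral base alone choose the α-carbon; it sets out from 5 and returns at 11. Enantioselective deprotonation of 5 with lithium bis[(R)-1-phenylethyl]amide and Me3SiCl in THF at −100 °C, a reaction established for 3-substituted cyclobutanones, would give silyl enol ether F1 with the double bond toward the future C4 (the base antipode that removes that proton is used). Mukaiyama–Michael addition of F1 to phenyl (E)-but-2-enoate F2 (from 7 and phenol with pyridine), under Me3SiOTf catalysis at −78 °C and anti to the acetal, would give keto ester F3. LiN(SiMe3)2 in THF at −78 °C would then form the C11 enolate, which acylates itself on the phenyl ester (intramolecular Claisen condensation) and gives 11.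

Step 10. What may go wrong: a second hydrogen-atom transfer reduces the C6 radical before it reaches C5, so that the isopropenyl group is merely hydrogenated; migration of the isovaleryl group between O9 and O7 in the open-chain substrate is a further risk. In the fallback the radical is generated by a tin hydride chain at high dilution from a tertiary selenide carried in from the aldol step; it sets out from 13 and returns at 19. 3-Methyl-3-(phenylselanyl)butan-2-one F4 (from 3-bromo-3-methylbutan-2-one and PhSeNa) would replace 14 in the boron aldol of step 8 and should give aldol adduct F5. The conditions of step 9 should then give diol monoester F6. Slow addition of Bu3SnH and AIBN in benzene at 80 °C would form the C6 radical by selenium abstraction; it should cyclise onto the hydrazone to 18, and NaOAc in EtOH would convert 18 into 19 as in step 10.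

Step 6. What may go wrong: the hydrazide adds to C5 but the adduct opens the four-membered ring by C5–C11 cleavage (retro-Claisen) instead of losing water, or condensation also occurs at C1. The fallback avoids the free dione; it sets out from iminium chloride 10 in the flask of step 5 and returns at 12. TsNHNH2 and NaOAc in MeCN would be added to 10 before any water, so that exchange of the amine for the hydrazide (transimination) gives 12 directly and releases 6; no new compound is involved.

Further compounds
F1 | step 5 | [3-(dimethoxymethyl)-3-methylcyclobut-1-en-1-yl]oxy(trimethyl)silane (C=C toward the future C4) | COC(OC)[C@@]1(C)CC(O[Si](C)(C)C)=C1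
F2 | step 5 | phenyl (E)-but-2-enoate | C/C=C/C(=O)Oc1ccccc1
F3 | step 5 | phenyl 3-[3-(dimethoxymethyl)-3-methyl-2-oxocyclobutyl]butanoate (side chain trans to the acetal; C3 unassigned) | COC(OC)[C@@]1(C)CC(=O)[C@@H]1C(C)CC(=O)Oc2ccccc2
F4 | step 10 | 3-methyl-3-(phenylselanyl)butan-2-one | CC(=O)C(C)(C)[Se]c1ccccc1
F5 | step 10 | (9R)-aldol adduct with C6 phenylselanyl group | CC(C)([Se]c1ccccc1)C(=O)C[C@@H](O)[C@@]2(C)[C@@H]3C(=O)C[C@@H](C)[C@H]2C3=NNS(=O)(=O)c4ccc(C)cc4
F6 | step 10 | (7R,9R)-anti-diol 9-O-isovalerate with C6 phenylselanyl group | CC(C)([Se]c1ccccc1)[C@H](O)C[C@@H](OC(=O)CC(C)C)[C@@]2(C)[C@@H]3C(=O)C[C@@H](C)[C@H]2C3=NNS(=O)(=O)c4ccc(C)cc4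
F0 | step 6 | none | none
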